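**Plan**
Locants: C-7' is the aryl-bearing and C-8' the CH2OH-bearing carbon of the dioxane ring, and C-9' is the CH2OH carbon. O-3, O-4 and O-5 are the oxygens of the trioxygenated stilbene ring.
Enabling feature: C-7' (O and aryl), C-8' (aryloxy, O-4) and C-9' (OH) show the atom pattern of a 2-aryl-3-aryloxyoxetane opened at its benzylic carbon by O-3, so the C-9' oxygen can come from an aldehyde.
Cuts: first the stilbene C=C, then O-3–C-7' of the dioxane (back to the oxetane), then C-7'–C-8' and O–C-9' of the oxetane ([2+2]). This leaves O-acetylsyringaldehyde and the 4-O-vinyl ether of a 3,5-disilylated methyl gallate.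
Forward: light closes the oxetane ring first, phenol attack on the strained ether closes the dioxane ring second, and the resorcinol ring is joined last through the alkene.
Stereochemistry: trans C-7'/C-8' comes from reversible closure of a planar quinone methide, (7'S,8'S) from two lipase passes at the C-9' carbinol, and the E-alkene from the phosphonate olefination.

Key step: step 6

Remark 1: the compounds between the photocycloaddition and the resolution are racemic and are drawn as the enantiomer that leads to the target.
Remark 2: the lipase is assumed to acylate the (7'S,8'S)-carbinol faster, by analogy with like-configured trans-3-aryl-2-hydroxymethylbenzodioxanes. If the sense is reversed, the alcohol left beyond half conversion is already the wanted enantiomer and the alcoholysis step lapses. The configuration is to be checked by electronic circular dichroism before going on.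

**Step 1**
Reactants: 1 methyl gallate; 2 benzyl bromide
Product: 3 methyl 4-(benzyloxy)-3,5-dihydroxybenzoate
Conditions: BnBr (1.0 equiv), KHCO3, DMF, rt to 40 °C
Reagents that add atoms: benzyl bromide, BrCc1ccccc1
Why: Williamson ether synthesis; the 4-OH is para to the ester and the most acidic of the three, so the weak base ionises only this site and one equivalent of halide alkylates it selectively.

**Step 2**
Reactants: 3 methyl 4-(benzyloxy)-3,5-dihydroxybenzoate; 4 tert-butyldimethylsilyl chloride
Product: 5 methyl 4-(benzyloxy)-3,5-bis[(tert-butyldimethylsilyl)oxy]benzoate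
Conditions: TBSCl (2.5 equiv), imidazole, DMF, rt
Reagents that add atoms: tert-butyldimethylsilyl chloride, CC(C)(C)[Si](C)(C)Cl
Why: Imidazole-promoted silylation of phenols; the two remaining hydroxyls are equivalent, and the ester and benzyl ether are inert.

**Step 3**
Reactants: 5 methyl 4-(benzyloxy)-3,5-bis[(tert-butyldimethylsilyl)oxy]benzoate
Product: 6 methyl 3,5-bis[(tert-butyldimethylsilyl)oxy]-4-hydroxybenzoate
Conditions: H2 (1 atm), Pd/C, EtOAc, rt
Reagents that add atoms: none
Why: Catalytic hydrogenolysis of a benzyl aryl ether under neutral conditions spares aryl silyl ethers and the ester, and forms no phenoxide that could start silyl migration.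

**Step 4**
Reactants: 6 methyl 3,5-bis[(tert-butyldimethylsilyl)oxy]-4-hydroxybenzoate; 7 vinyl acetate
Product: 8 methyl 3,5-bis[(tert-butyldimethylsilyl)oxy]-4-(vinyloxy)benzoate
Conditions: vinyl acetate (excess), [Ir(cod)Cl]2 (2 mol%), Na2CO3 (0.6 equiv), toluene, 100 °C
Reagents that add atoms: vinyl acetate, C=COC(C)=O
Why: Iridium-catalysed transfer vinylation of phenols; the phenoxide adds to vinyl acetate bound to monovalent iridium and acetate leaves by β-elimination, and because the 4-phenoxide para to the ester is the most stable anion available, silyl migration from O-3 is disfavoured.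

**Step 5**
Reactants: 9 syringaldehyde; 10 acetic anhydride
Product: 11 4-acetoxy-3,5-dimethoxybenzaldehyde
Conditions: Ac2O, pyridine, CH2Cl2, 0 °C to rt
Reagents that add atoms: acetic anhydride, CC(=O)OC(C)=O
Why: Acylation of a phenol with an anhydride; it removes the phenolic O–H, which would quench the excited carbonyl by hydrogen transfer, and weakens the para donor.

**Step 6**
Reactants: 8 methyl 3,5-bis[(tert-butyldimethylsilyl)oxy]-4-(vinyloxy)benzoate; 11 4-acetoxy-3,5-dimethoxybenzaldehyde
Product: 12 (±)-trans-oxetane methyl 4-{[(2R*,3S*)-2-(4-acetoxy-3,5-dimethoxyphenyl)oxetan-3-yl]oxy}-3,5-bis[(tert-butyldimethylsilyl)oxy]benzoate; 13 its (2S*,3S*) cis epimer at C-7'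
Conditions: hν (350 nm, borosilicate glass), 8 (0.25 M) in degassed benzene, 11 added in portions, 15–20 °C; chromatography on Et3N-washed silica, unreacted 8 recovered
Reagents that add atoms: none
Why: Light of 350 nm is absorbed only by aldehyde 11, whose triplet (the acyl group on the para oxygen damps its donor strength and keeps n,π* character within reach) attacks the unsubstituted vinyl carbon C-9' of 8 through oxygen; the triplet 1,4-biradical so formed, with one centre on aryloxy-bearing C-8' and one on benzylic C-7', crosses to the singlet and collapses by C-7'–C-8' bonding. This is the Paternò–Büchi reaction of aromatic aldehydes with enol ethers, which is known to give 3-alkoxy-2-aryloxetanes. The one ring closed, the oxetane, arises by a stepwise [2+2] cycloaddition, O–C-9' first and recombination of the 1,4-biradical second. C-8' is created without facial bias, so 12 and 13 are racemic and the absolute configuration is chosen only in steps 8 and 9; C-7' is set relative to C-8' by the biradical conformation at intersystem crossing, and the expected mixture is harmless because step 7 erases this centre. The selectivity needed is that of orientation (3-aryloxy, not the 2-aryloxy acetal), and it rests on the better stabilised α-aryloxy radical; the two ortho silyloxy groups turn the benzoate ring out of conjugation with the ether oxygen, so its lone pair feeds the vinyl group as in an alkyl vinyl ether. Slow addition of 11 to concentrated 8 holds down aldehyde self-reaction, and the acid-labile acetal regioisomer is removed on chromatography.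

**Step 7**
Reactants: 12 (±)-trans-oxetane; 13 (±)-cis-oxetane
Product: 16 (±)-trans-benzodioxane methyl (2S*,3S*)-8-hydroxy-3-(4-hydroxy-3,5-dimethoxyphenyl)-2-(hydroxymethyl)-2,3-dihydro-1,4-benzodioxine-6-carboxylate, via triphenol oxetane 14 (not isolated), via p-quinone methide 15 (not isolated)
Conditions: K2CO3 (4 equiv), MeOH–THF, Ar, 0 °C to rt; AcOH quench, solvent exchange; camphorsulfonic acid (10 mol%), MeCN, 0 °C to rt
Reagents that add atoms: none
Why: Base-mediated methanolysis frees the three phenols (aryl acetates and the aryl silyl ethers of an electron-poor ring are both labile to K2CO3/MeOH, while the methyl ester only exchanges with itself), and the known acid-catalysed opening of a 2-aryloxetane at its benzylic carbon by an oxygen nucleophile follows: the para phenol expels the protonated ring oxygen with release of about 25 kcal/mol of strain, planar C-7' of 15 is captured by the flanking phenol in a 6-exo closure (O-3 and O-5 are equivalent), and the reversible addition should settle on the diequatorial trans ring from both oxetane epimers, as in the quinone methide closure of oxidative benzodioxane neolignan couplings.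

**Step 8**
Reactants: 16 (±)-trans-benzodioxane triol; 7 vinyl acetate
Product: 17 methyl (2S,3S)-2-(acetoxymethyl)-8-hydroxy-3-(4-hydroxy-3,5-dimethoxyphenyl)-2,3-dihydro-1,4-benzodioxine-6-carboxylate
Conditions: immobilised Candida antarctica lipase B, vinyl acetate (3 equiv), MTBE–acetone, 35 °C, stopped at about 40% conversion; chromatography
Reagents that add atoms: vinyl acetate, C=COC(C)=O
Why: Lipase-catalysed kinetic resolution by irreversible transesterification; only the primary C-9' hydroxyl is acylated (phenols and the benzoate are left alone) and the adjacent C-8' centre makes one enantiomer react faster, a discrimination known for 2-hydroxymethyl-1,4-benzodioxanes, and since the relative configuration is already trans this fixes C-7' and C-8' together.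

**Step 9**
Reactants: 17 (2S,3S)-acetate
Product: 18 methyl (2S,3S)-8-hydroxy-3-(4-hydroxy-3,5-dimethoxyphenyl)-2-(hydroxymethyl)-2,3-dihydro-1,4-benzodioxine-6-carboxylate
Conditions: immobilised Candida antarctica lipase B, n-BuOH (10 equiv), MTBE, 40 °C, stopped short of full conversion
Reagents that add atoms: none
Why: Lipase-catalysed alcoholysis, the reverse of step 8 with the same enantiomer preference, so residual (2R,3R)-acetate stays behind and the selectivities of the two passes multiply, while the neutral medium avoids quinone methide formation.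

**Step 10**
Reactants: 18 (2S,3S)-triol; 4 tert-butyldimethylsilyl chloride
Product: 19 methyl (2S,3S)-8-[(tert-butyldimethylsilyl)oxy]-2-{[(tert-butyldimethylsilyl)oxy]methyl}-3-{4-[(tert-butyldimethylsilyl)oxy]-3,5-dimethoxyphenyl}-2,3-dihydro-1,4-benzodioxine-6-carboxylate
Conditions: TBSCl (4.5 equiv), imidazole, DMF, rt
Reagents that add atoms: tert-butyldimethylsilyl chloride, CC(C)(C)[Si](C)(C)Cl
Why: Imidazole-promoted silylation of two phenols and one primary alcohol masks every acidic proton for the hydride and carbanion steps, and capping the syringyl phenol blocks ionisation at C-7'.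

**Step 11**
Reactants: 19 tris-silyl ether ester
Product: 20 the corresponding (2S,3S)-benzodioxin-6-ylmethanol (CO2Me replaced by CH2OH)
Conditions: i-Bu2AlH (3 equiv), CH2Cl2, −78 to −20 °C; aq. potassium sodium tartrate
Reagents that add atoms: none
Why: Hydride reduction of an aromatic ester to the benzylic alcohol; silyl ethers and the benzodioxane are inert at low temperature.

**Step 12**
Reactants: 20 benzylic alcohol; 21 triethyl phosphite
Product: 23 diethyl {[(2S,3S)-benzodioxin-6-yl]methyl}phosphonate (CH2OH of 20 replaced by CH2P(O)(OEt)2), via benzylic bromide 22 (not isolated)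
Conditions: CBr4, PPh3, CH2Cl2, 0 °C; short silica plug, concentration; P(OEt)3 (neat), 120 °C
Reagents that add atoms: triethyl phosphite, CCOP(OCC)OCC; tetrabromomethane, BrC(Br)(Br)Br (bromine of 22 only)
Why: Appel bromination under neutral conditions followed by the Michaelis–Arbuzov reaction; the electron-rich benzylic bromide is not stored but heated at once with the phosphite, and no stereocentre takes part.

**Step 13**
Reactants: 24 3,5-dihydroxybenzaldehyde; 4 tert-butyldimethylsilyl chloride
Product: 25 3,5-bis[(tert-butyldimethylsilyl)oxy]benzaldehyde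
Conditions: TBSCl (2.5 equiv), imidazole, DMF, rt
Reagents that add atoms: tert-butyldimethylsilyl chloride, CC(C)(C)[Si](C)(C)Cl
Why: Imidazole-promoted silylation of phenols; the aldehyde is untouched.

**Step 14**
Reactants: 23 phosphonate; 25 3,5-bis[(tert-butyldimethylsilyl)oxy]benzaldehyde
Product: 26 penta-O-TBS ether of the target, (E)-stilbene with (2S,3S)-benzodioxane
Conditions: KN(SiMe3)2, THF, −78 °C, then 25, to rt
Reagents that add atoms: none
Why: Horner–Wadsworth–Emmons olefination; benzylic phosphonate anions and aromatic aldehydes give E-stilbenes through reversible addition and preferred collapse of the anti adduct, the non-nucleophilic amide base spares the aryl silyl ethers, and C-7' and C-8' carry no acidic hydrogen.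

**Step 15**
Reactants: 26 penta-O-TBS ether
Product: 27 target, 5-[(E)-2-[(2S,3S)-8-hydroxy-3-(4-hydroxy-3,5-dimethoxyphenyl)-2-(hydroxymethyl)-2,3-dihydro-1,4-benzodioxin-6-yl]ethenyl]benzene-1,3-diol
Conditions: Bu4NF/AcOH (1:1, 6 equiv), THF, Ar, dark, 0 °C to rt
Reagents that add atoms: none
Why: Fluoride-mediated desilylation; the acetic acid buffer keeps the phenols protonated so no syringyl phenoxide can open the dioxane and epimerise C-7', and exclusion of light protects the E-alkene.

**Compound list**
1 | methyl gallate (methyl 3,4,5-trihydroxybenzoate) | COC(=O)c1cc(O)c(O)c(O)c1 | starting material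
2 | benzyl bromide | BrCc1ccccc1 | starting material
3 | methyl 4-(benzyloxy)-3,5-dihydroxybenzoate | COC(=O)c1cc(O)c(OCc2ccccc2)c(O)c1 | intermediate
4 | tert-butyldimethylsilyl chloride | CC(C)(C)[Si](C)(C)Cl | starting material
5 | methyl 4-(benzyloxy)-3,5-bis[(tert-butyldimethylsilyl)oxy]benzoate | COC(=O)c1cc(O[Si](C)(C)C(C)(C)C)c(OCc2ccccc2)c(O[Si](C)(C)C(C)(C)C)c1 | intermediate
6 | methyl 3,5-bis[(tert-butyldimethylsilyl)oxy]-4-hydroxybenzoate | COC(=O)c1cc(O[Si](C)(C)C(C)(C)C)c(O)c(O[Si](C)(C)C(C)(C)C)c1 | intermediate
7 | vinyl acetate | C=COC(C)=O | starting material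
8 | methyl 3,5-bis[(tert-butyldimethylsilyl)oxy]-4-(vinyloxy)benzoate | C=COc1c(O[Si](C)(C)C(C)(C)C)cc(C(=O)OC)cc1O[Si](C)(C)C(C)(C)C | intermediate
9 | syringaldehyde | COc1cc(C=O)cc(OC)c1O | starting material
10 | acetic anhydride | CC(=O)OC(C)=O | starting material
11 | 4-acetoxy-3,5-dimethoxybenzaldehyde | COc1cc(C=O)cc(OC)c1OC(C)=O | intermediate
12 | (±)-trans-oxetane, drawn (2R,3S) = (7'R,8'S) | COc1cc([C@H]2OC[C@@H]2Oc3c(O[Si](C)(C)C(C)(C)C)cc(C(=O)OC)cc3O[Si](C)(C)C(C)(C)C)cc(OC)c1OC(C)=O | intermediate
13 | (±)-cis-oxetane, drawn (2S,3S) = (7'S,8'S) | COc1cc([C@@H]2OC[C@@H]2Oc3c(O[Si](C)(C)C(C)(C)C)cc(C(=O)OC)cc3O[Si](C)(C)C(C)(C)C)cc(OC)c1OC(C)=O | intermediate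
14 | (±)-methyl 3,5-dihydroxy-4-{[2-(4-hydroxy-3,5-dimethoxyphenyl)oxetan-3-yl]oxy}benzoate, epimer mixture at C-7', C-8' drawn S | COc1cc(C2OC[C@@H]2Oc3c(O)cc(C(=O)OC)cc3O)cc(OC)c1O | intermediate
15 | (±)-p-quinone methide, methyl 4-{[1-(3,5-dimethoxy-4-oxocyclohexa-2,5-dien-1-ylidene)-3-hydroxypropan-2-yl]oxy}-3,5-dihydroxybenzoate, drawn (2R) | COC1=CC(=C[C@H](CO)Oc2c(O)cc(C(=O)OC)cc2O)C=C(OC)C1=O | intermediate
16 | (±)-trans-benzodioxane triol ester, drawn (2S,3S) | COc1cc([C@@H]2Oc3cc(C(=O)OC)cc(O)c3O[C@H]2CO)cc(OC)c1O | intermediate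
17 | (2S,3S)-9'-O-acetate | COc1cc([C@@H]2Oc3cc(C(=O)OC)cc(O)c3O[C@H]2COC(C)=O)cc(OC)c1O | intermediate
18 | (2S,3S)-benzodioxane triol ester, single enantiomer | COc1cc([C@@H]2Oc3cc(C(=O)OC)cc(O)c3O[C@H]2CO)cc(OC)c1O | intermediate
19 | (2S,3S)-tris-TBS ether ester | COc1cc([C@@H]2Oc3cc(C(=O)OC)cc(O[Si](C)(C)C(C)(C)C)c3O[C@H]2CO[Si](C)(C)C(C)(C)C)cc(OC)c1O[Si](C)(C)C(C)(C)C | intermediate
20 | (2S,3S)-tris-TBS benzylic alcohol | COc1cc([C@@H]2Oc3cc(CO)cc(O[Si](C)(C)C(C)(C)C)c3O[C@H]2CO[Si](C)(C)C(C)(C)C)cc(OC)c1O[Si](C)(C)C(C)(C)C | intermediate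
21 | triethyl phosphite | CCOP(OCC)OCC | starting material
22 | (2S,3S)-tris-TBS benzylic bromide | COc1cc([C@@H]2Oc3cc(CBr)cc(O[Si](C)(C)C(C)(C)C)c3O[C@H]2CO[Si](C)(C)C(C)(C)C)cc(OC)c1O[Si](C)(C)C(C)(C)C | intermediate
23 | (2S,3S)-tris-TBS diethyl benzylphosphonate | COc1cc([C@@H]2Oc3cc(CP(=O)(OCC)OCC)cc(O[Si](C)(C)C(C)(C)C)c3O[C@H]2CO[Si](C)(C)C(C)(C)C)cc(OC)c1O[Si](C)(C)C(C)(C)C | intermediate
24 | 3,5-dihydroxybenzaldehyde | O=Cc1cc(O)cc(O)c1 | starting material
25 | 3,5-bis[(tert-butyldimethylsilyl)oxy]benzaldehyde | O=Cc1cc(O[Si](C)(C)C(C)(C)C)cc(O[Si](C)(C)C(C)(C)C)c1 | intermediate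
26 | penta-O-TBS (E)-stilbene, (2S,3S) | COc1cc([C@@H]2Oc3cc(/C=C/c4cc(O[Si](C)(C)C(C)(C)C)cc(O[Si](C)(C)C(C)(C)C)c4)cc(O[Si](C)(C)C(C)(C)C)c3O[C@H]2CO[Si](C)(C)C(C)(C)C)cc(OC)c1O[Si](C)(C)C(C)(C)C | intermediate
27 | CNP0319597.1, (7'S,8'S), E | COc1cc([C@@H]2Oc3cc(/C=C/c4cc(O)cc(O)c4)cc(O)c3O[C@H]2CO)cc(OC)c1O | target

**Totals**
Total steps: 15. Longest linear sequence: 13 steps (1–4, 6–12, 14, 15).

**Steps most likely to fail**

**Step 6.** A low-lying π,π* triplet of the trioxygenated aldehyde may add too slowly to the vinyl ether. Hydrogen abstraction and pinacol coupling of the aldehyde, loss of excitation to the benzoate chromophore, or oxygen attack at the substituted vinyl carbon could then take over. The fallback gives up light for an oxidative phenol coupling and sets out from 9 and 1. Syringaldehyde 9 is condensed with monoethyl malonate (pyridine, piperidine; Knoevenagel–Doebner) to ethyl (E)-sinapate F1. Reduction with i-Bu2AlH gives sinapyl alcohol F2. Ag2CO3 in benzene–acetone then couples F2 with methyl gallate 1. The gallate 4-O radical joins C-8' of the sinapyl radical, which gives quinone methide 15, and its closure rejoins the route at 16.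

**Step 8.** The stereocentre lies one carbon away from the reacting oxygen and bears an oxygen itself, so the enzyme may discriminate poorly or prefer the other enantiomer. The fallback replaces kinetic resolution by covalent diastereomers and sets out from 16. All three hydroxyls are acylated with (1S)-camphanic chloride (Et3N, DMAP, CH2Cl2). This gives the (7'S,8'S)-tris-camphanate F3 and the (7'R,8'R)-tris-camphanate F4, which are separated by fractional crystallisation or chromatography. The known configuration of the acyl group lets X-ray analysis assign the two. Brief methanolysis of F3 (K2CO3, MeOH, 0 °C, Ar) comes back to the route at 18.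

**Step 4.** At 100 °C with carbonate, the silyl group may migrate from O-3 to the crowded 4-phenoxide, so that the less hindered oxygen is vinylated. The hindered phenoxide may also simply be acetylated by vinyl acetate. The fallback builds the vinyl group by elimination under neutral conditions and sets out from 6. Mitsunobu etherification with 2-(phenylselanyl)ethanol (PPh3, diisopropyl azodicarboxylate, THF) gives the 2-(phenylselanyl)ethyl ether F5. NaIO4 (NaHCO3, MeOH–H2O) oxidises it to the selenoxide F6. Syn elimination of F6 in warm toluene with i-Pr2NH comes back to the route at 8.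

**Further compounds**
F1 | step 6 | ethyl (E)-sinapate | CCOC(=O)/C=C/c1cc(OC)c(O)c(OC)c1
F2 | step 6 | sinapyl alcohol | OC/C=C/c1cc(OC)c(O)c(OC)c1
F3 | step 8 | (7'S,8'S)-tris-[(1S,4R)-camphanate] of 16 | COc1cc([C@@H]2Oc3cc(C(=O)OC)cc(OC(=O)[C@@]45CC[C@@](C)(C(=O)O4)C5(C)C)c3O[C@H]2COC(=O)[C@@]45CC[C@@](C)(C(=O)O4)C5(C)C)cc(OC)c1OC(=O)[C@@]45CC[C@@](C)(C(=O)O4)C5(C)C
F4 | step 8 | (7'R,8'R)-tris-[(1S,4R)-camphanate] of 16 | COc1cc([C@H]2Oc3cc(C(=O)OC)cc(OC(=O)[C@@]45CC[C@@](C)(C(=O)O4)C5(C)C)c3O[C@@H]2COC(=O)[C@@]45CC[C@@](C)(C(=O)O4)C5(C)C)cc(OC)c1OC(=O)[C@@]45CC[C@@](C)(C(=O)O4)C5(C)C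
F5 | step 4 | methyl 3,5-bis[(tert-butyldimethylsilyl)oxy]-4-[2-(phenylselanyl)ethoxy]benzoate | COC(=O)c1cc(O[Si](C)(C)C(C)(C)C)c(OCC[Se]c2ccccc2)c(O[Si](C)(C)C(C)(C)C)c1
F6 | step 4 | methyl 3,5-bis[(tert-butyldimethylsilyl)oxy]-4-[2-(phenylseleninyl)ethoxy]benzoate | COC(=O)c1cc(O[Si](C)(C)C(C)(C)C)c(OCC[Se](=O)c2ccccc2)c(O[Si](C)(C)C(C)(C)C)c1
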